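(The numbers are those of an exercise, and the outcome is calculated.)

Put the four vessels side by side and ask how much of the way to equilibrium each one covers.

    starting material ⇌ product (K1 = 2.1, k1 = 0.0011 min⁻¹)

| flask | starting material | time | remark |
|---|---|---|---|
| east | 0.050 M | 8.0 h | plug flow through a tube for 8.0 h, no back-mixing |
| south-west | 0.050 M | 8.0 h | everything together in a closed stirred flask, run for 8.0 h |
| north | 0.050 M |  | one stirred flow tank at steady state, fed with the mixture as stated, mean residence time 8.0 h |
| west | 0.050 M |  | a single well-mixed tank run continuously and read at steady state, 80.0 h in it on average |

- the set-up with the highest amount of product at the outlet or at the end, in percent of the starting material put in ("none" if the first two lie within 2 percentage points) (east / south-west / north / west / none)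
- amount of product at the outlet or at the end, in percent of the starting material put in, east
- amount of product at the outlet or at the end, in percent of the starting material put in, south-west
- amount of product at the outlet or at the end, in percent of the starting material put in, north
- amount of product at the outlet or at the end, in percent of the starting material put in, west

Where is the ceiling? Product over starting material at equilibrium is 2.1, so product stands at 67.7% of the charge.

How fast is it approached? Call the sum of the forward and back rate constants the relaxation rate, 0.0974 h⁻¹: the gap to equilibrium closes at that rate.

The east tube and the south-west flask? The tube has no back-mixing, the closed flask takes in nothing new, and each runs 8.0 h, which is 0.779 relaxation times. The gap shrinks exponentially, so each covers 54.1% of the way and gives 36.7% product.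

And the north tank, where the reaction runs at outlet composition? Iterate. Ignoring the way back gives 34.6%. Putting that answer into the way back gives 28.9%, and going round once more gives 29.8%. The rounds close on 29.7%, which is the ceiling times N/(1+N), with N the relaxation times spent in the tank on average. So the north tank gives less than the east tube.

Then what of the west tank? It has ten times the mean residence time of the north tank, 7.79 relaxation times on average, so it covers 88.6% of the way, more than the east tube's 54.1%. I put west first.

The forecast also names west, with 36.7% east, 36.7% south-west, 29.7% north and 60% west, on the ground that “its tenfold longer residence time carries it close to equilibrium”.

The simulation gives west as best, at 60.0%, against 36.7% east, 36.7% south-west and 29.7% north. In the west tank c(starting material) reads 0.0200 M, which is 40.0% of the charge. The relaxation rate of 0.0974 h⁻¹ over 80.0 h on average puts the west tank 88.6% of the way to the ceiling of 67.7%, which is 60.0% product.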